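- The number I steer by is 74.3%. In the noon run at 8.00 h, starting material and product leave 5.4 percentage points of the charge unfound, while the catalyst ratio c(precatalyst)/c(starting material) is 7.27%. The first divided by the second I call the held share.

| flask | starting material | precatalyst | temperature | remark | time |
|---|---|---|---|---|---|
| dawn | 0.069 M | 8 mM | 80 °C | run made earlier |  |
| noon | 0.11 M | 8 mM | 102 °C | run made earlier |  |
| dusk | 0.13 M | 8 mM | 80 °C | run made earlier |  |
| teal | 0.080 M | 8.0 mM |  | at 70 °C until 15 h, from then on at 110 °C | 50 h |
| amber | 0.15 M | 8.0 mM |  | at 70 °C throughout | 50 h |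

| run | time / h | product / % | starting material / % |
|---|---|---|---|
| dawn | 5.00 | 27.5 | 70.5 |
| dawn | 12.0 | 63.1 | 32.6 |
| dawn | 15.0 | 71.7 | 22.8 |
| dawn | 25.0 | 87.4 | 7.3 |
| noon | 0.833 | 19.3 | 77.5 |
| noon | 2.50 | 49.5 | 46.8 |
| noon | 5.00 | 68.2 | 25.5 |
| noon | 8.00 | 80.6 | 14.0 |
| dusk | 2.50 | 9.0 | 91.2 |
| dusk | 8.00 | 41.5 | 55.6 |
| dusk | 15.0 | 65.7 | 31.3 |
| dusk | 25.0 | 82.5 | 14.3 |

(readings scatter by 0.5 percentage points)

- the earlier runs were read with a standard deviation of 0.5 points

* which one finishes higher in amount of product, in percent of the starting material charged ("neither" within 2 percentage points) (teal / amber / neither)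
* amount of product at the end, in percent of the starting material charged, teal
* amount of product at the end, in percent of the starting material charged, amber

- I suppose the unfound part sits on the catalyst, one per catalyst. My zero is then the even case, and the dusk run's last reading gives 52.0%, about half. Product is then the charge minus starting material left minus held share times catalyst ratio. These readings each carry a scatter of 0.5 points.
- Charge: by hand, with the precatalyst held at 8.0 mM, a larger charge lowers the catalyst ratio, which is 10.0% in teal and 5.33% in amber. In the runs at 80 °C, the dusk run has 31.3% starting material left at 15.0 h and the dawn run 22.8%, so the larger charge lags.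
- Temperature: by hand, warming speeds the flask. The noon run reaches 14.0% left by 8.00 h, where the dusk run needs 25.0 h for 14.3%, but the charges differ too, 0.11 M against 0.13 M. The held share read from the noon run is also higher than the one read from the dusk run, and the same two settings differ there.
- Time: teal has 35.0 h hot, 4.38 times the noon run's span, so I count no starting material left and, with the held share of the hot noon run, reckon 92.6%. For amber I take 50 h at 70 °C as worth the dusk run's 25.0 h at 80 °C, and, with the dusk run's held share, reckon 82.9%.
- The forecast says teal, with 91% for teal and 77% for amber, and of the rate constant falling as the charge rises it says: “This fits saturation with product binding”. My amber stands 5.9 points above it.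
- Teal ends at 91.8% and amber at 84.0%, so teal finishes higher, and the forecast's amber is 7 points low. At the end of teal, catalyst intermediate is the resting state, with 81.7% of the catalyst against 18.3% free, and it keeps 8.17% of the charge. The held share gave 7.43% for that amount.

    starting material + free catalyst → catalyst intermediate (k = 0.00350 /M/s, Ea = 73.0 kJ/mol)
    catalyst intermediate ⇌ free catalyst + product (K = 0.110 M, k = 0.00580 /s, Ea = 107 kJ/mol, ΔH = −52.0 kJ/mol)
    precatalyst → free catalyst (k = 1.90 × 10⁻⁵ /s, Ea = 114 kJ/mol)
    (constants at 70 °C)

- Take teal read at 20 h, with 10.8% starting material left: the held share gives 81.8% product. The computed flask has 81.2%, with 7.99% of the charge in catalyst intermediate.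

The numbers in the tables were computed with constants of no real substance, noise included.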